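Everything rests on opening ring C at three bonds, C4a–C4, C4–C3 and O1–C2. The ring C carbonyl C4 has only C4a of ring A and C3 as carbon neighbours, and O1 hangs on C8a ortho to C4a, so C4 can be delivered as CO gas, ring A as an ortho-iodophenol and C3–C2 with ring B as a terminal arylalkyne. One palladium-catalysed operation joins the three and closes ring C as an achiral flavone. The iodide is mirror-symmetric 2-iodo-5-methoxy-4,6-dimethylresorcinol, whose two hydroxyls are equivalent, so no oxygen needs to be distinguished before coupling. C2 is set afterwards by asymmetric copper hydride reduction, and ring B becomes the quinone last.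

Key step: step 6

Remark: with the priorities O1 > C1' (ring B) > C3 > H the stereocentre of the target is 2S, and the same descriptor holds for every chiral compound of the route.
Assumption: (S)-DTBM-SEGPHOS is written in step 8 as the ligand hand that sends hydride to the Re face of C2; a small-scale run has to confirm the sense, and the (R)-ligand is used if it proves opposite.

Step 1
Reactants: 1 methyl 2,4,6-trihydroxybenzoate
Product: 3 methyl 2,4,6-trihydroxy-3,5-dimethylbenzoate, via monomethyl ester 2 (not isolated)
Conditions: MeI (2.1 equiv), NaOMe (3 equiv), MeOH, 0 °C to reflux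
Reagents that add atoms: iodomethane, CI
Why: Nuclear C-methylation of a phloroglucinol: in methanol the phloroglucinolate reacts with the soft electrophile MeI at its two free ring carbons (the ester blocks the third), and holding MeI near two equivalents should limit further alkylation to dearomatised gem-dimethyl products.

Step 2
Reactants: 3 methyl 2,4,6-trihydroxy-3,5-dimethylbenzoate
Product: 4 methyl 2,6-dihydroxy-4-methoxy-3,5-dimethylbenzoate
Conditions: Me2SO4 (1.05 equiv), K2CO3 (1.1 equiv), acetone, rt to 40 °C
Reagents that add atoms: dimethyl sulfate, COS(=O)(=O)OC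
Why: Williamson O-methylation: the 4-hydroxyl, para to the ester, is the most acidic and the only one not hydrogen-bonded to the ester, so one equivalent of the hard electrophile Me2SO4 should methylate it alone.

Step 3
Reactants: 4 methyl 2,6-dihydroxy-4-methoxy-3,5-dimethylbenzoate
Product: 6 5-methoxy-4,6-dimethylbenzene-1,3-diol, via carboxylic acid 5 (not isolated)
Conditions: KOH (20 % aq.), N2, reflux; then HCl to pH 1, 60 °C
Reagents that add atoms: none
Why: Saponification followed by decarboxylation of a 2,6-dihydroxybenzoic acid: acid 5, with hydroxyl groups at both ortho positions and a para methoxy group, is protonated at the ipso carbon and should lose CO2 on gentle warming, leaving the symmetric resorcinol with the methoxy group between the two methyl groups.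

Step 4
Reactants: 6 5-methoxy-4,6-dimethylbenzene-1,3-diol
Product: 7 2-iodo-5-methoxy-4,6-dimethylbenzene-1,3-diol
Conditions: NIS (1.0 equiv), MeCN, 0 °C, dark
Reagents that add atoms: N-iodosuccinimide, O=C1CCC(=O)N1I
Why: Electrophilic aromatic iodination: the only unsubstituted ring carbon lies between the two hydroxyl groups, so one equivalent of NIS at low temperature can give only the 2-iodide.

Step 5
Reactants: 8 2,4,5-trimethoxybenzaldehyde
Product: 10 1-ethynyl-2,4,5-trimethoxybenzene, via diazoalkene 9 (not isolated)
Conditions: dimethyl (1-diazo-2-oxopropyl)phosphonate (1.3 equiv), K2CO3 (2 equiv), MeOH, 0 °C to rt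
Reagents that add atoms: dimethyl (1-diazo-2-oxopropyl)phosphonate (Ohira–Bestmann reagent), CC(=O)C(=[N+]=[N-])P(=O)(OC)OC
Why: Seyferth–Gilbert homologation with the Ohira–Bestmann reagent: methoxide removes the acetyl group to give the diazomethylphosphonate anion, which olefinates the aldehyde to diazoalkene 9, and loss of N2 with a 1,2-hydrogen shift should give the terminal alkyne under conditions mild enough for the electron-rich arene.

Step 6
Reactants: 7 2-iodo-5-methoxy-4,6-dimethylbenzene-1,3-diol; 10 1-ethynyl-2,4,5-trimethoxybenzene; 11 carbon monoxide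
Product: 14 5-hydroxy-7-methoxy-6,8-dimethyl-2-(2,4,5-trimethoxyphenyl)-4H-chromen-4-one, via ynone 12 (not isolated), via enaminone 13 (not isolated)
Conditions: PdCl2(PPh3)2 (5 mol %), CO (10 bar), Et2NH, 100–120 °C, autoclave
Reagents that add atoms: none
Why: Zerovalent palladium formed from PdCl2(PPh3)2 inserts into the C–I bond of 7, CO insertion gives the aroyl complex ArC(O)PdI(PPh3)2, and coupling with the amine-activated alkyne followed by reductive elimination gives ynone 12, which forms C4a–C4 and C4–C3. Diethylamine then adds to the ynone to give enaminone 13, and one of the two equivalent hydroxyl groups attacks the amine-bearing carbon and expels diethylamine, which forms O1–C2. Ring C is closed in this way by a 6-endo-trig conjugate addition followed by elimination. The closest known reaction type is the carbonylative Sonogashira coupling of 2-iodophenols with terminal alkynes in a secondary amine, which ends in cyclisation to flavones. No stereocentre is formed. The step needs CO uptake to outrun direct alkyne coupling, which CO pressure and the electron-rich aryl palladium species favour, and it needs 6-endo closure in place of 5-exo closure to an aurone, which the enaminone secures because C2 is its only electrophilic carbon, while the mirror symmetry of 7 leaves no choice between the two oxygens.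

Step 7
Reactants: 14 5-hydroxy-7-methoxy-6,8-dimethyl-2-(2,4,5-trimethoxyphenyl)-4H-chromen-4-one
Product: 15 5-(benzyloxy)-7-methoxy-6,8-dimethyl-2-(2,4,5-trimethoxyphenyl)-4H-chromen-4-one
Conditions: BnBr (1.5 equiv), K2CO3 (3 equiv), DMF, 70 °C
Reagents that add atoms: benzyl bromide, BrCc1ccccc1
Why: Williamson etherification: the 5-hydroxyl is the only free hydroxyl of the robust, achiral flavone, and although it is hydrogen-bonded to C4=O, K2CO3 in warm DMF should benzylate it, so that the hydride step meets no acidic proton.

Step 8
Reactants: 15 5-(benzyloxy)-7-methoxy-6,8-dimethyl-2-(2,4,5-trimethoxyphenyl)-4H-chromen-4-one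
Product: 17 (S)-5-(benzyloxy)-7-methoxy-6,8-dimethyl-2-(2,4,5-trimethoxyphenyl)chroman-4-one, via silyl enol ether 16 (not isolated)
Conditions: Cu(OAc)2 (5 mol %), (S)-DTBM-SEGPHOS (5.5 mol %), (EtO)2MeSiH (3 equiv), THF, 0 °C to rt; then aq. NH4F, MeOH, 0 °C
Reagents that add atoms: none
Why: Copper hydride-catalysed asymmetric conjugate reduction of a β,β-disubstituted enone: the bisphosphine-bound CuH made from Cu(OAc)2 and the silane adds hydride to the Re face of C2 under control of the chiral ligand and so sets the 2S centre, the copper enolate is trapped as silyl enol ether 16 so that O1 is not expelled, and near-neutral fluoride hydrolysis should then release the ketone without touching C2.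

Step 9
Reactants: 17 (S)-5-(benzyloxy)-7-methoxy-6,8-dimethyl-2-(2,4,5-trimethoxyphenyl)chroman-4-one
Product: 18 (S)-5-hydroxy-7-methoxy-6,8-dimethyl-2-(2,4,5-trimethoxyphenyl)chroman-4-one
Conditions: H2 (1 atm), 10 % Pd/C, EtOAc, rt
Reagents that add atoms: none
Why: Catalytic hydrogenolysis of a benzyl aryl ether: the O–CH2Ph bond is cleaved on Pd/C in a neutral solvent, under which the hindered C2–O1 bond, the ketone and the 2S centre should stay intact if the reaction is stopped at full conversion.

Step 10
Reactants: 18 (S)-5-hydroxy-7-methoxy-6,8-dimethyl-2-(2,4,5-trimethoxyphenyl)chroman-4-one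
Product: 19 2-[(2S)-5-hydroxy-7-methoxy-6,8-dimethyl-4-oxochroman-2-yl]-5-methoxycyclohexa-2,5-diene-1,4-dione
Conditions: (NH4)2Ce(NO3)6 (2.5 equiv), MeCN/H2O (2:1), 0 °C, 15 min; neutral to slightly acidic work-up
Reagents that add atoms: water, O
Why: Oxidative demethylation of a para-dimethoxyarene to a para-quinone: two equivalents of tetravalent cerium oxidise ring B, the most electron-rich ring, water adds at C2' and C5' and methanol is lost, so the 1,4-quinone keeps the 4'-methoxy group, while ring A is deactivated by the hydrogen-bonded ketone and the short, cold, acidic conditions should not epimerise C2.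

Compound list
1 | methyl 2,4,6-trihydroxybenzoate | COC(=O)c1c(O)cc(O)cc1O | starting material
2 | methyl 2,4,6-trihydroxy-3-methylbenzoate (monomethyl ester) | COC(=O)c1c(O)c(C)c(O)cc1O | intermediate
3 | methyl 2,4,6-trihydroxy-3,5-dimethylbenzoate | COC(=O)c1c(O)c(C)c(O)c(C)c1O | intermediate
4 | methyl 2,6-dihydroxy-4-methoxy-3,5-dimethylbenzoate | COC(=O)c1c(O)c(C)c(OC)c(C)c1O | intermediate
5 | 2,6-dihydroxy-4-methoxy-3,5-dimethylbenzoic acid | OC(=O)c1c(O)c(C)c(OC)c(C)c1O | intermediate
6 | 5-methoxy-4,6-dimethylbenzene-1,3-diol | COc1c(C)c(O)cc(O)c1C | intermediate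
7 | 2-iodo-5-methoxy-4,6-dimethylbenzene-1,3-diol | COc1c(C)c(O)c(I)c(O)c1C | intermediate
8 | 2,4,5-trimethoxybenzaldehyde | COc1cc(OC)c(C=O)cc1OC | starting material
9 | 1-(2-diazoethenyl)-2,4,5-trimethoxybenzene (diazoalkene) | COc1cc(OC)c(C=C=[N+]=[N-])cc1OC | intermediate
10 | 1-ethynyl-2,4,5-trimethoxybenzene | COc1cc(OC)c(C#C)cc1OC | intermediate
11 | carbon monoxide | [C-]#[O+] | starting material
12 | 1-(2,6-dihydroxy-4-methoxy-3,5-dimethylphenyl)-3-(2,4,5-trimethoxyphenyl)prop-2-yn-1-one (ynone) | COc1cc(OC)c(C#CC(=O)c2c(O)c(C)c(OC)c(C)c2O)cc1OC | intermediate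
13 | (E)-3-(diethylamino)-1-(2,6-dihydroxy-4-methoxy-3,5-dimethylphenyl)-3-(2,4,5-trimethoxyphenyl)prop-2-en-1-one (enaminone) | CCN(CC)/C(=C/C(=O)c1c(O)c(C)c(OC)c(C)c1O)c1cc(OC)c(OC)cc1OC | intermediate
14 | 5-hydroxy-7-methoxy-6,8-dimethyl-2-(2,4,5-trimethoxyphenyl)-4H-chromen-4-one | COc1cc(OC)c(-c2cc(=O)c3c(O)c(C)c(OC)c(C)c3o2)cc1OC | intermediate
15 | 5-(benzyloxy)-7-methoxy-6,8-dimethyl-2-(2,4,5-trimethoxyphenyl)-4H-chromen-4-one | COc1cc(OC)c(-c2cc(=O)c3c(OCc4ccccc4)c(C)c(OC)c(C)c3o2)cc1OC | intermediate
16 | (S)-{[5-(benzyloxy)-7-methoxy-6,8-dimethyl-2-(2,4,5-trimethoxyphenyl)-2H-chromen-4-yl]oxy}diethoxy(methyl)silane (silyl enol ether) | COc1cc(OC)c([C@@H]2C=C(O[Si](C)(OCC)OCC)c3c(OCc4ccccc4)c(C)c(OC)c(C)c3O2)cc1OC | intermediate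
17 | (S)-5-(benzyloxy)-7-methoxy-6,8-dimethyl-2-(2,4,5-trimethoxyphenyl)chroman-4-one | COc1cc(OC)c([C@@H]2CC(=O)c3c(OCc4ccccc4)c(C)c(OC)c(C)c3O2)cc1OC | intermediate
18 | (S)-5-hydroxy-7-methoxy-6,8-dimethyl-2-(2,4,5-trimethoxyphenyl)chroman-4-one | COc1cc(OC)c([C@@H]2CC(=O)c3c(O)c(C)c(OC)c(C)c3O2)cc1OC | intermediate
19 | 2-[(2S)-5-hydroxy-7-methoxy-6,8-dimethyl-4-oxochroman-2-yl]-5-methoxycyclohexa-2,5-diene-1,4-dione | COC1=CC(=O)C([C@@H]2CC(=O)c3c(O)c(C)c(OC)c(C)c3O2)=CC1=O | target

Total step count: 10
Longest linear sequence: 9 steps (steps 1–4 and 6–10)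

Steps most likely to fail

Step 6. Oxidative addition into the electron-rich C–I bond flanked by two oxygen substituents may be slow. Loss of iodine, capture of the aroyl palladium species by diethylamine, or coupling without CO uptake followed by closure to a benzofuran may then take over. The fallback takes C4 from an acetyl group instead of CO. Setting out from 6, C-acetylation at its only free ring carbon with Ac2O and BF3·OEt2 should give 1-(2,6-dihydroxy-4-methoxy-3,5-dimethylphenyl)ethan-1-one F1. Claisen–Schmidt condensation of F1 with aldehyde 8 (KOH, EtOH) should give the chalcone (E)-1-(2,6-dihydroxy-4-methoxy-3,5-dimethylphenyl)-3-(2,4,5-trimethoxyphenyl)prop-2-en-1-one F2. Oxidative cyclisation of F2 with catalytic I2 in DMSO at 120 °C should close ring C and come back to the route at flavone 14.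

Step 8. Hydride transfer to the hindered, electron-rich C2 (an ortho-methoxyaryl group on a vinylogous ester) may be slow or poorly face-selective. The copper enolate may also expel O1 before silyl transfer, which opens ring C and leads to further reduction of the open-chain enone. The fallback hydrogenates to the alcohol and re-oxidises. Setting out from 15, asymmetric hydrogenation with a chiral ruthenium N-heterocyclic carbene catalyst, made from Ru(cod)(2-methylallyl)2, a C2-symmetric chiral imidazolinium tetrafluoroborate and KOtBu under H2 pressure, is a known reduction of flavones. With the ligand hand chosen for 2S it should give the cis alcohol (2S,4S)-5-(benzyloxy)-7-methoxy-6,8-dimethyl-2-(2,4,5-trimethoxyphenyl)chroman-4-ol F3. Oxidation of the C4 alcohol with Dess–Martin periodinane buffered with NaHCO3 comes back to the route at 17.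

Step 10. The one-electron oxidation may not stay on the para-dimethoxy pair of ring B. The free ring A phenol may be oxidised, the C2–H bond next to the oxidised ring may be lost (dehydrogenation or opening of ring C), or the adjacent 4',5'-dimethoxy pair may give an ortho-quinone. The fallback oxidises before deprotection and then removes the benzyl group without hydrogen. Setting out from 17, (NH4)2Ce(NO3)6 in MeCN/H2O at 0 °C, with the phenol still benzylated, should give 2-[(2S)-5-(benzyloxy)-7-methoxy-6,8-dimethyl-4-oxochroman-2-yl]-5-methoxycyclohexa-2,5-diene-1,4-dione F4. Chelation-assisted cleavage of the benzyl ether peri to C4=O with BCl3 in CH2Cl2 at −78 °C should then give the target 19.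

Further compounds
F1 | step 6 | 1-(2,6-dihydroxy-4-methoxy-3,5-dimethylphenyl)ethan-1-one | CC(=O)c1c(O)c(C)c(OC)c(C)c1O
F2 | step 6 | (E)-1-(2,6-dihydroxy-4-methoxy-3,5-dimethylphenyl)-3-(2,4,5-trimethoxyphenyl)prop-2-en-1-one | COc1cc(OC)c(/C=C/C(=O)c2c(O)c(C)c(OC)c(C)c2O)cc1OC
F3 | step 8 | (2S,4S)-5-(benzyloxy)-7-methoxy-6,8-dimethyl-2-(2,4,5-trimethoxyphenyl)chroman-4-ol | COc1cc(OC)c([C@@H]2C[C@H](O)c3c(OCc4ccccc4)c(C)c(OC)c(C)c3O2)cc1OC
F4 | step 10 | 2-[(2S)-5-(benzyloxy)-7-methoxy-6,8-dimethyl-4-oxochroman-2-yl]-5-methoxycyclohexa-2,5-diene-1,4-dione | COC1=CC(=O)C([C@@H]2CC(=O)c3c(OCc4ccccc4)c(C)c(OC)c(C)c3O2)=CC1=O
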